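The route rests on disconnecting the C2–C3 bond of ring C. In flavanone numbering, C2–H is flanked by O1 and by the electron-rich ring B, which makes it a hydridic benzylic ether C–H bond lying 1,6 to C3. A chiral dirhodium carboxylate converts a C3 diazo group into a carbenoid that inserts into this bond, so one operation forms C2–C3, closes ring C and sets the (S)-configured C2. The precursor is a ring A aryl diazomethyl ketone carrying the intact 4-methoxy-3-prenylbenzyl group as an ether on the oxygen that becomes O1 and triisopropylsilyl ethers on the future O5 and O7; buffered fluoride then releases the target.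

Key step: step 7

Assumption: the enantiomer of Rh2(PTTL)4 is chosen so that its sense of induction on this substrate favours the (2S) product.

Step 1
Reactants: 1 3-bromo-4-methoxybenzaldehyde
Product: 2 2-(3-bromo-4-methoxyphenyl)-1,3-dioxolane
Conditions: HOCH2CH2OH (3 equiv), TsOH·H2O (2 mol %), toluene, reflux, Dean–Stark
Reagents that add atoms: ethylene glycol, OCCO
Why: Acid-catalysed acetalisation with azeotropic removal of water (dioxolane protection) should convert the aldehyde cleanly into an acetal that is inert to the organolithium of step 2.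

Step 2
Reactants: 2 2-(3-bromo-4-methoxyphenyl)-1,3-dioxolane; 3 prenyl bromide
Product: 7 4-methoxy-3-(3-methylbut-2-en-1-yl)benzaldehyde, via aryllithium 4 (not isolated), via arylcopper 5 (not isolated), via prenylated dioxolane 6 (not isolated)
Conditions: n-BuLi, THF, −78 °C; CuBr·SMe2 (1.0 equiv), −78 to −40 °C; 3, −40 to 0 °C; then 1 M aq HCl, THF, rt
Reagents that add atoms: prenyl bromide, CC(C)=CCBr; water, O
Why: Bromine–lithium exchange, favoured by the ortho methoxy group, followed by transmetalation to copper and allylic substitution at the unhindered primary carbon of prenyl bromide (SN2-type copper-mediated allylation) should give the linear prenyl arene, and the dilute acid of the work-up hydrolyses the dioxolane (acetal hydrolysis) without affecting the trisubstituted alkene.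

Step 3
Reactants: 7 4-methoxy-3-(3-methylbut-2-en-1-yl)benzaldehyde
Product: 8 [4-methoxy-3-(3-methylbut-2-en-1-yl)phenyl]methanol
Conditions: NaBH4, MeOH, 0 °C
Reagents that add atoms: none
Why: Sodium borohydride reduction of an aromatic aldehyde is fast and chemoselective at 0 °C, so the benzylic alcohol should form without touching the alkene or the methyl ether.

Step 4
Reactants: 9 2',4',6'-trihydroxyacetophenone (dried beforehand)
Product: 10 1-[2-hydroxy-4,6-bis(triisopropylsilyloxy)phenyl]ethanone
Conditions: i-Pr3SiCl (2.1 equiv), imidazole (4.5 equiv), DMF, 0 °C to rt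
Reagents that add atoms: triisopropylsilyl chloride, CC(C)[Si](Cl)(C(C)C)C(C)C
Why: Silylation of phenols with a silyl chloride and imidazole should take the para hydroxyl and one ortho hydroxyl while the remaining ortho hydroxyl stays masked by its hydrogen bond to the carbonyl group, and because the two ortho positions are equivalent only one bis-silyl ether can result.

Step 5
Reactants: 10 1-[2-hydroxy-4,6-bis(triisopropylsilyloxy)phenyl]ethanone; 8 [4-methoxy-3-(3-methylbut-2-en-1-yl)phenyl]methanol
Product: 11 1-[2-{[4-methoxy-3-(3-methylbut-2-en-1-yl)benzyl]oxy}-4,6-bis(triisopropylsilyloxy)phenyl]ethanone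
Conditions: PPh3, DIAD, THF, 0 °C to rt
Reagents that add atoms: none
Why: Mitsunobu etherification suits this pair because the phenol, acidified by the ortho acyl group, is a competent pronucleophile, the primary benzylic alcohol is readily activated as its alkoxyphosphonium salt, and the neutral redox conditions spare the aryl silyl ethers that a basic alkylation would endanger.

Step 6
Reactants: 11 1-[2-{[4-methoxy-3-(3-methylbut-2-en-1-yl)benzyl]oxy}-4,6-bis(triisopropylsilyloxy)phenyl]ethanone
Product: 13 2-diazo-1-[2-{[4-methoxy-3-(3-methylbut-2-en-1-yl)benzyl]oxy}-4,6-bis(triisopropylsilyloxy)phenyl]ethanone, via trifluoroacetyl diketone 12 (not isolated)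
Conditions: LiN(SiMe3)2 (1.1 equiv), THF, −78 °C; CF3CO2CH2CF3 (1.2 equiv), −78 °C; 5% aq HCl quench, crude 12 taken up in MeCN without purification; 4-AcNHC6H4SO2N3 (1.5 equiv), Et3N (1.5 equiv), H2O (1 equiv), MeCN, rt
Reagents that add atoms: 4-acetamidobenzenesulfonyl azide, CC(=O)Nc1ccc(cc1)S(=O)(=O)N=[N+]=[N-] (the two diazo nitrogens); 2,2,2-trifluoroethyl trifluoroacetate, O=C(OCC(F)(F)F)C(F)(F)F (its CF3CO group stays only in 12)
Why: Danheiser detrifluoroacetylative diazo transfer: the kinetic lithium enolate of the methyl ketone undergoes Claisen-type C-acylation by the trifluoroethyl ester, and the resulting activated 1,3-diketone accepts the diazo group from the sulfonyl azide (Regitz transfer) with loss of the trifluoroacetyl group as its N-sulfonyl amide, a sequence that is reliable for aryl methyl ketones and mild enough for the silyl ethers, the benzyl ether and the alkene.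

Step 7
Reactants: 13 2-diazo-1-[2-{[4-methoxy-3-(3-methylbut-2-en-1-yl)benzyl]oxy}-4,6-bis(triisopropylsilyloxy)phenyl]ethanone
Product: 14 (2S)-2-[4-methoxy-3-(3-methylbut-2-en-1-yl)phenyl]-5,7-bis(triisopropylsilyloxy)chroman-4-one [(S)-5,7-bis(triisopropylsilyloxy)-4'-methoxy-3'-prenylflavanone]
Conditions: Rh2(PTTL)4, dirhodium tetrakis[N-phthaloyl-tert-leucinate] (1 mol %, the enantiomer that gives 14), dry CH2Cl2 (0.01 M), 0 °C, slow addition of 13
Reagents that add atoms: none
Why: Rh2(PTTL)4 expels N2 from 13 to give an electrophilic divalent rhodium carbenoid at C3, which takes up the C2–H bond in a concerted, asynchronous three-centre transition state (hydride-like shift towards C3 together with C2–C3 bond formation and release of the catalyst). The closest known reaction type is the chiral dirhodium carboxylate-catalysed intramolecular C–H insertion of ortho-alkoxyaryl diazomethyl ketones into the ether α-C–H bond, which gives 2-substituted chroman-4-ones; 13 is a 2-aryl member of that class. Ring C closes by 1,6-insertion through a six-membered transition state, the only low-strain option because the position 1,5 to the carbenoid is the ether oxygen itself and the aryl ketone tether is rigid. The C2 stereocentre is set by catalyst control: the N-phthaloyl-tert-leucinate ligands shape a chiral pocket around the carbenoid that selects one of the two enantiotopic benzylic hydrogens, with no stereochemical input from the substrate, and the neutral, non-enolising conditions leave the new centre untouched. The step needs chemoselectivity for this C–H bond over oxonium ylide formation at either ortho oxygen, over cyclopropanation of the prenyl alkene and over addition to ring B; this should be secured by the double activation of C2–H by O1 and the para-methoxyaryl ring, by the low basicity of an aryl ether oxygen conjugated to the ketone, by the bulk and the lack of activated C–H bonds of the triisopropylsilyl group at O5, and by slow addition at high dilution, which suppresses bimolecular attack on the remote alkene.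

Step 8
Reactants: 14 (2S)-2-[4-methoxy-3-(3-methylbut-2-en-1-yl)phenyl]-5,7-bis(triisopropylsilyloxy)chroman-4-one
Product: 15 4'-O-methyllicoflavanone [(2S)-5,7-dihydroxy-2-[4-methoxy-3-(3-methylbut-2-en-1-yl)phenyl]chroman-4-one]
Conditions: Bu4NF (2.5 equiv), AcOH (2.5 equiv), THF, 0 °C
Reagents that add atoms: none
Why: Fluoride-induced desilylation, driven by the strong Si–F bond, cleaves aryl silyl ethers quickly at 0 °C, and the acetic acid buffer keeps the liberated phenols protonated so that base-induced opening of ring C to the chalcone (retro-oxa-Michael) and with it racemisation at C2 should not set in.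

Compound list
1 | 3-bromo-4-methoxybenzaldehyde | COc1ccc(C=O)cc1Br | starting material
2 | 2-(3-bromo-4-methoxyphenyl)-1,3-dioxolane | COc1ccc(C2OCCO2)cc1Br | intermediate
3 | prenyl bromide (1-bromo-3-methylbut-2-ene) | CC(C)=CCBr | starting material
4 | [5-(1,3-dioxolan-2-yl)-2-methoxyphenyl]lithium (aryllithium, not isolated) | COc1ccc(C2OCCO2)cc1[Li] | intermediate
5 | [5-(1,3-dioxolan-2-yl)-2-methoxyphenyl]copper (arylcopper, not isolated) | COc1ccc(C2OCCO2)cc1[Cu] | intermediate
6 | 2-[4-methoxy-3-(3-methylbut-2-en-1-yl)phenyl]-1,3-dioxolane (prenylated dioxolane, not isolated) | COc1ccc(C2OCCO2)cc1CC=C(C)C | intermediate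
7 | 4-methoxy-3-(3-methylbut-2-en-1-yl)benzaldehyde | COc1ccc(C=O)cc1CC=C(C)C | intermediate
8 | [4-methoxy-3-(3-methylbut-2-en-1-yl)phenyl]methanol | COc1ccc(CO)cc1CC=C(C)C | intermediate
9 | 2',4',6'-trihydroxyacetophenone | CC(=O)c1c(O)cc(O)cc1O | starting material
10 | 1-[2-hydroxy-4,6-bis(triisopropylsilyloxy)phenyl]ethanone | CC(=O)c1c(O)cc(O[Si](C(C)C)(C(C)C)C(C)C)cc1O[Si](C(C)C)(C(C)C)C(C)C | intermediate
11 | 1-[2-{[4-methoxy-3-(3-methylbut-2-en-1-yl)benzyl]oxy}-4,6-bis(triisopropylsilyloxy)phenyl]ethanone | CC(=O)c1c(OCc2ccc(OC)c(CC=C(C)C)c2)cc(O[Si](C(C)C)(C(C)C)C(C)C)cc1O[Si](C(C)C)(C(C)C)C(C)C | intermediate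
12 | 4,4,4-trifluoro-1-[2-{[4-methoxy-3-(3-methylbut-2-en-1-yl)benzyl]oxy}-4,6-bis(triisopropylsilyloxy)phenyl]butane-1,3-dione (trifluoroacetyl diketone, not isolated) | O=C(CC(=O)C(F)(F)F)c1c(OCc2ccc(OC)c(CC=C(C)C)c2)cc(O[Si](C(C)C)(C(C)C)C(C)C)cc1O[Si](C(C)C)(C(C)C)C(C)C | intermediate
13 | 2-diazo-1-[2-{[4-methoxy-3-(3-methylbut-2-en-1-yl)benzyl]oxy}-4,6-bis(triisopropylsilyloxy)phenyl]ethanone | [N-]=[N+]=CC(=O)c1c(OCc2ccc(OC)c(CC=C(C)C)c2)cc(O[Si](C(C)C)(C(C)C)C(C)C)cc1O[Si](C(C)C)(C(C)C)C(C)C | intermediate
14 | (2S)-2-[4-methoxy-3-(3-methylbut-2-en-1-yl)phenyl]-5,7-bis(triisopropylsilyloxy)chroman-4-one | COc1ccc([C@@H]2CC(=O)c3c(O[Si](C(C)C)(C(C)C)C(C)C)cc(O[Si](C(C)C)(C(C)C)C(C)C)cc3O2)cc1CC=C(C)C | intermediate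
15 | 4'-O-methyllicoflavanone, (2S)-5,7-dihydroxy-2-[4-methoxy-3-(3-methylbut-2-en-1-yl)phenyl]chroman-4-one | COc1ccc([C@@H]2CC(=O)c3c(O)cc(O)cc3O2)cc1CC=C(C)C | target

Total step count: 8
Longest linear sequence: 7 steps (steps 1, 2, 3, 5, 6, 7 and 8, from 1 to 15); step 4 is the one-step side branch to ring A.

Steps most likely to fail

Step 7. The chiral carboxylate may discriminate poorly between the two enantiotopic benzylic hydrogens, so that the flavanone forms with insufficient enantiomeric purity. Fallback: setting out from 13, decomposition with achiral Rh2(OAc)4 in CH2Cl2 would give racemic 5,7-bis(triisopropylsilyloxy)-4'-methoxy-3'-prenylflavanone F1. Kinetic resolution of F1 by Noyori-type asymmetric transfer hydrogenation, a known way to resolve racemic flavanones, would follow. It would use RuCl[TsDPEN](p-cymene) with HCO2H/Et3N, in the antipode that consumes the (2R)-ketone, expected to be the (R,R)-complex. The (2R)-enantiomer would be reduced to (2R,4R)-2-[4-methoxy-3-(3-methylbut-2-en-1-yl)phenyl]-5,7-bis(triisopropylsilyloxy)chroman-4-ol F2, separable by chromatography. The (2S)-ketone would be left untouched, and the route is rejoined at 14.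

Step 6. The lithium enolate, flanked by two ortho substituents, may be C-acylated incompletely or may take up the neighbouring silyl group by anionic oxygen-to-oxygen migration, leaving no activated methylene for diazo transfer. Fallback: setting out from 11, condensation with Me2NCH(OMe)2 in toluene at 90 °C, with no strong base, would give (E)-3-(dimethylamino)-1-[2-{[4-methoxy-3-(3-methylbut-2-en-1-yl)benzyl]oxy}-4,6-bis(triisopropylsilyloxy)phenyl]prop-2-en-1-one F3. Sulfonyl azides add to such N,N-dimethyl enaminones, and the cycloadduct fragments to the diazomethyl ketone and an N-sulfonylformamidine. Treatment of F3 with 4-acetamidobenzenesulfonyl azide in MeCN at rt should therefore deliver 13, where the route is rejoined.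

Step 5. Etherification of the hydrogen-bonded phenol may be slow, and the activated electron-rich benzylic alcohol may be diverted to C-benzylation of ring A or to alkylation of the hydrazide by-product. Fallback: setting out from 8, PBr3 with a little pyridine in Et2O at 0 °C would give 4-(bromomethyl)-1-methoxy-2-(3-methylbut-2-en-1-yl)benzene F4, used at once. Williamson alkylation of phenol 10 with F4 and K2CO3 in dry acetone at rt would then give 11, where the route is rejoined. Any silyl shift between the two equivalent ortho oxygens under these mildly basic conditions would be degenerate.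

Further compounds
F1 | step 7 | racemic 2-[4-methoxy-3-(3-methylbut-2-en-1-yl)phenyl]-5,7-bis(triisopropylsilyloxy)chroman-4-one | COc1ccc(C2CC(=O)c3c(O[Si](C(C)C)(C(C)C)C(C)C)cc(O[Si](C(C)C)(C(C)C)C(C)C)cc3O2)cc1CC=C(C)C
F2 | step 7 | (2R,4R)-2-[4-methoxy-3-(3-methylbut-2-en-1-yl)phenyl]-5,7-bis(triisopropylsilyloxy)chroman-4-ol | COc1ccc([C@H]2C[C@@H](O)c3c(O[Si](C(C)C)(C(C)C)C(C)C)cc(O[Si](C(C)C)(C(C)C)C(C)C)cc3O2)cc1CC=C(C)C
F3 | step 6 | (E)-3-(dimethylamino)-1-[2-{[4-methoxy-3-(3-methylbut-2-en-1-yl)benzyl]oxy}-4,6-bis(triisopropylsilyloxy)phenyl]prop-2-en-1-one | CN(C)/C=C/C(=O)c1c(OCc2ccc(OC)c(CC=C(C)C)c2)cc(O[Si](C(C)C)(C(C)C)C(C)C)cc1O[Si](C(C)C)(C(C)C)C(C)C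
F4 | step 5 | 4-(bromomethyl)-1-methoxy-2-(3-methylbut-2-en-1-yl)benzene | COc1ccc(CBr)cc1CC=C(C)C
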